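The vessel is a closed, stirred flask at constant volume and temperature, in which catalyst Jo turns substrate Qa and reagent Aj into product Ji.

| setting | grey | teal | flask |
|---|---|---|---|
| Qa | 0.050 M | 0.050 M | 0.050 M |
| Aj | 0.14 M | 0.22 M | 0.100 M |
| Jo | 1.2 mM | 1.2 mM | 1.2 mM |
| remark | run made earlier | run made earlier |  |

- grey (time / min: Ji / %): 2.50: 33; 8.00: 71; 12.0: 80; 20.0: 93
- teal (time / min: Ji / %): 5.00: 62; 10.0: 78; 15.0: 89; 20.0: 97

(each reading ± 2 percentage points)

- factor on the rate of making Ji when 50% of the Qa are converted if Jo is charged twice over
- factor on the rate when 50% of the Qa are converted if Jo is charged at 12 mM instead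

- the numbers in the tables scatter with a standard deviation of 2 percentage points
- no earlier run changes the charge of Jo; that part of a forecast is a guess

Minutes of the meeting. The first speaker noted that the flask is charged with Qa at 0.050 M and Aj at 0.100 M, so Qa is the limiting reagent. Assuming one Aj is spent per Ji, she wrote the balance of Aj as its charge minus the converted Qa. That makes 0.0750 M for A_h, the Aj standing when 50% of the Qa is converted.

The second speaker applied A_h to the earlier runs. It is 0.115 M for grey and 0.195 M for teal, a factor of 1.70. Yet grey read 80% at 12.0 min and teal read 78% at 10.0 min, each reading scattering by 2 percentage points.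

The first speaker replied that, with the Qa and Aj charges held, comparing rates when 50% of the Qa is converted keeps Qa and A_h equal for both Jo charges asked about. Her own reckoning therefore took the charge factors, 2 and 10.0, supposing that the working share of Jo stays the same; she called this a guess, since no run varies Jo.

The forecaster gave 1.9 (1.4 to 2.4) and 8.5 (3 to 13), starting from a first-order catalyst as the simplest expectation, allowing that half-order behaviour, aggregation or a background route could lower it, and adding of the tenfold charge: “saturation or aggregation is likelier there, so I shade it slightly below ten and keep it wide”.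

The simulation gives 2.45 and 16.2, above both forecast ranges.

    Qa + Jo ⇌ QaJo (K = 20.0 M⁻¹, k = 4.60 M⁻¹ s⁻¹)
    Aj + QaJo → AjQaJo (k = 8.90 M⁻¹ s⁻¹)
    AjQaJo → Jo + Ji (k = 0.780 s⁻¹)
    Jo ⇌ Vy (K = 1.10, k = 0.00390 s⁻¹)

The flask has 50% of its Qa converted at 4.78 min, and Vy, outside the working round, holds 23.8% of the catalyst charged at 2.00 min and 47.4% at 10.0 min. At the same A_h, the rate per Jo charged is 1.23 and 1.62 times that of the flask. With Aj charged at 0.200 M, A_h becomes 0.175 M, a factor of 2.33, while the time until 50% of the Qa is converted changes by a factor of 0.819.

(The runs were generated by integration for substances that don't exist, and the scatter is random.)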